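**Retrosynthetic overview**
1. Target: 8β-acyloxy-5α,10α-epoxy-germacra-3,11(13)-dien-12,6α-olide with C15 as CO2Me. Last disconnections: CO2Me ⇐ CHO; Δ3 ⇐ saturated C4 aldehyde; C5–O bond ⇐ transannular oxa-Michael addition of a 10α-hydroxyl to a C15 enal.
2. The 10α-hydroxyl comes from outer-face dihydroxylation of Δ1(10) followed by C1 deoxygenation; C15 is oxidised by allylic oxidation; the C8 ester comes from eupatolide and an epoxy acid made from tiglic acid by Sharpless epoxidation.
3. Eupatolide ⇐ (+)-germacrene A by three P450 oxidations (C12 acid, 8β-OH, 6α-OH with lactonisation).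
4. Feature carrying the strategy: the ten-membered carbocycle C1–C10 with C14 on C10, C15 on C4 and the C11–C13 unit on C7 (a germacrane). It is closed at C6–C7 (the C1–C10 bond of the farnesyl chain) by germacrene A synthase acting on farnesyl diphosphate.
5. Ring order: carbocycle (step 3), γ-lactone (step 6), side-chain oxirane (step 8, separate branch), both oxepane rings of the C5–O–C10 bridge (step 15).

Key step: step 3

Remark: germacrane numbering is used for all cyclic compounds; the bond closed in the key step is C1–C10 of farnesyl diphosphate, which is C6–C7 of the germacrane; α/β refer to the usual planar projection with H-7 α.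
Remark: the 2,3-epoxy-2-methylbutanoyl group of the target has its two methyl groups cis (2S,3R), so it is the epoxide of tiglic (not angelic) acid.
Remark: the C5–O bond of the target lies on the face opposite to the one that reagents reach when they attack a 4,5-olefin from outside the ring; the oxygen is therefore placed on C10 first (outer face) and carried across the ring to C5.
Remark: the P450 steps are written for microsomal enzyme with NADPH recycling; the same enzymes can be run in whole yeast cells without change of the chemistry.

Step 1
Reactants: 1 (2E,6E)-farnesol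
Product: 2 (2E,6E)-farnesyl bromide
Conditions: PBr3 (0.4 equiv), Et2O, −10 to 0 °C
Reagents that add atoms: phosphorus tribromide, BrP(Br)Br
Why: Conversion of a primary allylic alcohol to the bromide with PBr3 (SN2 on the phosphite ester), which at low temperature should keep the 2E olefin and avoid allylic transposition.

Step 2
Reactants: 2 (2E,6E)-farnesyl bromide
Product: 3 (2E,6E)-farnesyl diphosphate (handled as the ammonium salt)
Conditions: (Bu4N)3HP2O7 (2 equiv), MeCN, rt; then cation exchange (NH4+ form), aq. NH4HCO3, lyophilise
Reagents that add atoms: tris(tetrabutylammonium) hydrogen diphosphate, CCCC[N+](CCCC)(CCCC)CCCC.CCCC[N+](CCCC)(CCCC)CCCC.CCCC[N+](CCCC)(CCCC)CCCC.OP(=O)([O-])OP(=O)([O-])[O-]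
Why: SN2 alkylation of the diphosphate anion by the primary allylic bromide, the standard diphosphorylation of allylic halides, which should leave both olefin geometries unchanged.

Step 3
Reactants: 3 (2E,6E)-farnesyl diphosphate
Product: 4 (R)-(+)-germacrene A
Conditions: recombinant germacrene A synthase (chicory or lettuce enzyme, expressed in E. coli), MgCl2 (10 mM), DTT, HEPES buffer pH 7.0, 30 °C, pentane overlay; cold pentane extraction, filtration through neutral alumina at 0 °C, storage in pentane at −20 °C
Reagents that add atoms: none
Why: The synthase binds the diphosphate through its Mg2+ cluster and ionises it to the (2E,6E)-farnesyl allyl cation; the distal C10=C11 π bond attacks C1 through C10, forming the C1–C10 bond of the farnesyl chain (C6–C7 of the germacrane), and the tertiary C11 cation loses a proton from a terminal methyl to give the isopropenyl group. This is the cation–olefin macrocyclisation of ionisation-type terpene synthases, and germacrene A synthases are characterised enzymes that carry out exactly this conversion. The ten-membered ring closes in the exo mode with respect to the attacking olefin (C11 stays outside the ring), that is by 1,10-closure. The single new stereocentre (farnesyl C10, germacrane C7) is fixed by the active-site fold, which presents one face of the C10=C11 olefin to C1 and should give the R configuration with H-7 α. The step needs 1,10- rather than 1,11- or 1,6-closure, retention of both E olefins and no second cyclisation, all of which the active-site contour secures. The pentane overlay, neutral pH and cold work-up should protect the product from acid-induced transannular cyclisation and Cope rearrangement.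

Step 4
Reactants: 4 (R)-(+)-germacrene A
Product: 7 germacrene A acid (germacra-1(10),4,11(13)-trien-12-oic acid), via 12-alcohol 5 (not isolated), via 12-aldehyde 6 (not isolated)
Conditions: yeast microsomes containing germacrene A oxidase (CYP71AV8) and a cytochrome P450 reductase, NADPH (cat.), D-glucose 6-phosphate, glucose-6-phosphate dehydrogenase, air, phosphate buffer pH 7.5, 30 °C
Reagents that add atoms: dioxygen, O=O
Why: Three successive P450 oxidations (hydrogen abstraction and oxygen rebound) at the allylic methyl of the isopropenyl group, the known function of this oxidase, take C12 to the acid without forming a stereocentre or touching C7.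

Step 5
Reactants: 7 germacrene A acid
Product: 8 8β-hydroxygermacrene A acid
Conditions: yeast microsomes containing germacrene A acid 8β-hydroxylase (CYP71BL1) and a cytochrome P450 reductase, NADPH (cat.), D-glucose 6-phosphate, glucose-6-phosphate dehydrogenase, air, phosphate buffer pH 7.5, 30 °C
Reagents that add atoms: dioxygen, O=O
Why: P450 hydroxylation of the C8 methylene with retention (abstraction and rebound), the known reaction of this enzyme, whose active site should deliver oxygen to the β face and so set C8 as R.

Step 6
Reactants: 8 8β-hydroxygermacrene A acid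
Product: 10 eupatolide (8β-hydroxycostunolide), via 6α-hydroxy acid 9 (not isolated)
Conditions: yeast microsomes containing eupatolide synthase (CYP71DD6) and a cytochrome P450 reductase, NADPH (cat.), D-glucose 6-phosphate, glucose-6-phosphate dehydrogenase, air, phosphate buffer pH 7.5, 30 °C
Reagents that add atoms: dioxygen, O=O
Why: Allylic P450 hydroxylation at C6 on the α face (enzyme control sets C6) is followed by spontaneous lactonisation of the 6α-hydroxyl onto the C12 acid, closing the trans-fused γ-lactone, which is the known course of this enzyme with the 8β-hydroxy acid.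

Step 7
Reactants: 11 tiglic acid
Product: 12 (E)-2-methylbut-2-en-1-ol
Conditions: LiAlH4, Et2O, 0 °C to rt; aqueous work-up
Reagents that add atoms: none
Why: Hydride reduction of the acid to the primary allylic alcohol (1,2-reduction), which should leave the trisubstituted E olefin untouched.

Step 8
Reactants: 12 (E)-2-methylbut-2-en-1-ol
Product: 13 [(2R,3R)-2,3-dimethyloxiran-2-yl]methanol
Conditions: Ti(OiPr)4 (10 mol%), D-(−)-diethyl tartrate (12 mol%), t-BuOOH (anhydrous, in decane), 4 Å molecular sieves, CH2Cl2, −20 °C
Reagents that add atoms: tert-butyl hydroperoxide, CC(C)(C)OO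
Why: Sharpless asymmetric epoxidation, in which the titanium complex of D-(−)-tartrate delivers oxygen to the olefin face that gives the (2R,3R) epoxy alcohol (the enantiomer of the 2S,3S series formed with L-(+)-tartrate from E allylic alcohols), the cis relation of the two methyl groups following from the E olefin.

Step 9
Reactants: 13 [(2R,3R)-2,3-dimethyloxiran-2-yl]methanol
Product: 14 (2S,3R)-2,3-dimethyloxirane-2-carboxylic acid
Conditions: RuCl3 (2 mol%), NaIO4 (3 equiv), MeCN/EtOAc/H2O, 0 °C to rt
Reagents that add atoms: sodium periodate, [Na+].[O-]I(=O)(=O)=O; water, O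
Why: RuO4 formed in the flask oxidises the primary alcohol through the aldehyde hydrate to the acid without opening the oxirane (oxidation of epoxy alcohols to glycidic acids); both centres are retained, C2 being renamed S only because CO2H now outranks C3.

Step 10
Reactants: 10 eupatolide; 14 (2S,3R)-2,3-dimethyloxirane-2-carboxylic acid
Product: 15 eupatolide 8-O-[(2S,3R)-2,3-epoxy-2-methylbutanoate]
Conditions: DCC (1.3 equiv), DMAP (0.2 equiv), CH2Cl2, 0 °C to rt
Reagents that add atoms: none
Why: Steglich esterification of the secondary 8β-hydroxyl through the acylpyridinium of 14 should proceed with retention at C8, the low temperature guarding the glycidic acid against decarboxylation.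

Step 11
Reactants: 15 eupatolide 8-O-[(2S,3R)-2,3-epoxy-2-methylbutanoate]
Product: 16 1β,10α-dihydroxy-1,10-dihydro derivative of 15 (1R,10R)
Conditions: OsO4 (2 mol%), N-methylmorpholine N-oxide (1.05 equiv), acetone/H2O 4:1, 0 °C
Reagents that add atoms: N-methylmorpholine N-oxide, C[N+]1([O-])CCOCC1; water, O
Why: Upjohn syn-dihydroxylation should take place at Δ1(10), the most electron-rich olefin (Δ4(5) is deactivated by the allylic lactone oxygen and the methylene lactone is electron-poor), from the exposed outer face of the E olefin in the crossed ring conformation with C14 β, the face that peracids also use, which sets the 10α-oxygen needed later.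

Step 12
Reactants: 16 1β,10α-diol
Product: 17 1-O-(phenoxythiocarbonyl) derivative of 16
Conditions: PhOC(S)Cl (1.2 equiv), pyridine (3 equiv), CH2Cl2, 0 °C
Reagents that add atoms: O-phenyl chlorothionoformate, S=C(Cl)Oc1ccccc1
Why: Thioacylation should occur only at the secondary C1 hydroxyl, the tertiary C10 hydroxyl being too hindered, and the mild base without DMAP should avoid closure to the cyclic thionocarbonate.

Step 13
Reactants: 17 1-O-(phenoxythiocarbonyl) derivative
Product: 18 10α-hydroxy-1,10-dihydro derivative of 15 (10S)
Conditions: Bu3SnH (1.5 equiv), Et3B (0.2 equiv), trace air, toluene, rt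
Reagents that add atoms: none
Why: Barton–McCombie deoxygenation (stannyl radical addition to C=S, β-scission to the secondary C1 radical, hydrogen transfer from Sn–H) removes the C1 oxygen at room temperature and leaves the C10 carbinol untouched, its descriptor changing to S only by priority.

Step 14
Reactants: 18 10α-hydroxy-1,10-dihydro derivative
Product: 19 15-hydroxy derivative of 18 with C4=C5 cis in the ring (CH2OH trans to C6)
Conditions: SeO2 (0.5 equiv), t-BuOOH (3 equiv, in decane), CH2Cl2, rt
Reagents that add atoms: selenium dioxide (oxygen carrier), O=[Se]=O; tert-butyl hydroperoxide, CC(C)(C)OO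
Why: Riley allylic oxidation: the ene reaction of SeO2 at C5 with a C15 hydrogen and the [2,3]-sigmatropic shift should place oxygen on C15 and re-form C4=C5, the methyl hydrogens being better aligned than the ring methylene as known for the C14 methyl of 4,5-epoxygermacranolides, where the ring olefin also turns cis; either olefin geometry serves step 15.

Step 15
Reactants: 19 15-hydroxy derivative
Product: 21 5α,10α-epoxy aldehyde (C15 aldehyde on sp3 C4; C4 epimers), via enal 20 (not isolated)
Conditions: MnO2 (15 equiv), CH2Cl2, rt; filter; DBU (0.2 equiv), CH2Cl2, 0 °C to rt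
Reagents that add atoms: none
Why: Allylic oxidation to the enal is followed by base-catalysed transannular oxa-Michael addition of the tertiary C10 alkoxide to C5, which closes both oxepane rings (7-exo for the ring through C6–C9, the same bond completing the ring through C1–C4); because a one-atom bridge across the ten-membered ring can only be out,out, the 10S oxygen should force the 5R (5α-O) configuration, and C4 forms as epimers that converge in step 16.

Step 16
Reactants: 21 5α,10α-epoxy aldehyde
Product: 22 5α,10α-epoxy-3-en-15-al
Conditions: IBX (3 equiv), DMSO/toluene 1:2, 70 °C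
Reagents that add atoms: none
Why: IBX-mediated α,β-dehydrogenation of the aldehyde through its enol should remove H-4 and a C3 hydrogen, since the only other β-hydrogen sits on the bridgehead C5 next to oxygen, and so gives the conjugated Δ3 enal and erases the C4 centre.

Step 17
Reactants: 22 5α,10α-epoxy-3-en-15-al
Product: 23 5α,10α-epoxy-3-en-15-oic acid
Conditions: NaClO2, NaH2PO4, 2-methyl-2-butene, t-BuOH/H2O, 0 °C to rt
Reagents that add atoms: sodium chlorite, [Na+].[O-]Cl=O
Why: Pinnick oxidation is selective for the aldehyde, and the scavenger removes hypochlorous acid before it can attack the olefins or the oxirane.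

Step 18
Reactants: 23 5α,10α-epoxy-3-en-15-oic acid
Product: 24 target (CNP0240298.1)
Conditions: MeI (3 equiv), K2CO3 (1.5 equiv), DMF, 0 °C to rt
Reagents that add atoms: iodomethane, CI
Why: SN2 O-methylation of the carboxylate under weakly basic, non-nucleophilic conditions should spare the methylene lactone and the epoxy ester.

**Compound list**
1 | (2E,6E)-farnesol | CC(C)=CCC/C(C)=C/CC/C(C)=C/CO | starting material
2 | (2E,6E)-farnesyl bromide | CC(C)=CCC/C(C)=C/CC/C(C)=C/CBr | intermediate
3 | (2E,6E)-farnesyl diphosphate (ammonium salt in practice, free acid drawn) | CC(C)=CCC/C(C)=C/CC/C(C)=C/COP(=O)(O)OP(=O)(O)O | intermediate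
4 | (R)-(+)-germacrene A | C=C(C)[C@H]1C/C=C(\C)CC/C=C(\C)CC1 | intermediate
5 | germacra-1(10),4,11(13)-trien-12-ol (formed in step 4, not isolated) | C=C(CO)[C@H]1C/C=C(\C)CC/C=C(\C)CC1 | intermediate
6 | germacra-1(10),4,11(13)-trien-12-al (formed in step 4, not isolated) | C=C(C=O)[C@H]1C/C=C(\C)CC/C=C(\C)CC1 | intermediate
7 | germacrene A acid | C=C(C(=O)O)[C@H]1C/C=C(\C)CC/C=C(\C)CC1 | intermediate
8 | 8β-hydroxygermacrene A acid (7R,8R) | C=C(C(=O)O)[C@H]1C/C=C(\C)CC/C=C(\C)C[C@H]1O | intermediate
9 | 6α,8β-dihydroxygermacrene A acid (formed in step 6, not isolated) | C=C(C(=O)O)[C@H]1[C@H](O)/C=C(\C)CC/C=C(\C)C[C@H]1O | intermediate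
10 | eupatolide (6R,7R,8R) | C=C1C(=O)O[C@@H]2/C=C(\C)CC/C=C(\C)C[C@@H](O)[C@@H]12 | intermediate
11 | tiglic acid | C/C=C(\C)C(=O)O | starting material
12 | (E)-2-methylbut-2-en-1-ol | C/C=C(\C)CO | intermediate
13 | [(2R,3R)-2,3-dimethyloxiran-2-yl]methanol | OC[C@@]1(C)O[C@@H]1C | intermediate
14 | (2S,3R)-2,3-dimethyloxirane-2-carboxylic acid | OC(=O)[C@@]1(C)O[C@@H]1C | intermediate
15 | eupatolide 8-O-[(2S,3R)-2,3-epoxy-2-methylbutanoate] | C=C1C(=O)O[C@@H]2/C=C(\C)CC/C=C(\C)C[C@@H](OC(=O)[C@@]3(C)O[C@@H]3C)[C@@H]12 | intermediate
16 | 1β,10α-dihydroxy-1,10-dihydro derivative of 15 (1R,10R) | C=C1C(=O)O[C@@H]2/C=C(\C)CC[C@@H](O)[C@](C)(O)C[C@@H](OC(=O)[C@@]3(C)O[C@@H]3C)[C@@H]12 | intermediate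
17 | 1-O-(phenoxythiocarbonyl) derivative of 16 | C=C1C(=O)O[C@@H]2/C=C(\C)CC[C@@H](OC(=S)Oc4ccccc4)[C@](C)(O)C[C@@H](OC(=O)[C@@]3(C)O[C@@H]3C)[C@@H]12 | intermediate
18 | 10α-hydroxy-1,10-dihydro derivative of 15 (10S) | C=C1C(=O)O[C@@H]2/C=C(\C)CCC[C@](C)(O)C[C@@H](OC(=O)[C@@]3(C)O[C@@H]3C)[C@@H]12 | intermediate
19 | 15-hydroxy derivative of 18, C3 and C6 cis on C4=C5 | C=C1C(=O)O[C@@H]2/C=C(/CO)CCC[C@](C)(O)C[C@@H](OC(=O)[C@@]3(C)O[C@@H]3C)[C@@H]12 | intermediate
20 | C15 enal of 19 (formed in step 15, not isolated) | C=C1C(=O)O[C@@H]2/C=C(/C=O)CCC[C@](C)(O)C[C@@H](OC(=O)[C@@]3(C)O[C@@H]3C)[C@@H]12 | intermediate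
21 | 8β-acyloxy-5α,10α-epoxygermacr-11(13)-en-12,6α-olid-15-al (5R,6S,7R,8R,10S; C4 epimers) | C=C1C(=O)O[C@H]2[C@H]1[C@H](OC(=O)[C@@]1(C)O[C@@H]1C)C[C@]1(C)CCCC(C=O)[C@H]2O1 | intermediate
22 | 8β-acyloxy-5α,10α-epoxygermacra-3,11(13)-dien-12,6α-olid-15-al | C=C1C(=O)O[C@H]2[C@H]1[C@H](OC(=O)[C@@]1(C)O[C@@H]1C)C[C@]1(C)CCC=C(C=O)[C@H]2O1 | intermediate
23 | 8β-acyloxy-5α,10α-epoxygermacra-3,11(13)-dien-12,6α-olid-15-oic acid | C=C1C(=O)O[C@H]2[C@H]1[C@H](OC(=O)[C@@]1(C)O[C@@H]1C)C[C@]1(C)CCC=C(C(=O)O)[C@H]2O1 | intermediate
24 | methyl 8β-[(2S,3R)-2,3-epoxy-2-methylbutanoyloxy]-5α,10α-epoxygermacra-3,11(13)-dien-12,6α-olid-15-oate (5R,6S,7R,8R,10S) | C=C1C(=O)O[C@H]2[C@H]1[C@H](OC(=O)[C@@]1(C)O[C@@H]1C)C[C@]1(C)CCC=C(C(=O)OC)[C@H]2O1 | target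

**Step count**
Total: 18 steps. Longest linear sequence: 15 steps (steps 1–6 and 10–18); the side chain takes steps 7–9.

**Steps most likely to fail**

Step 14 (allylic oxidation at C15). The ene reaction may be slow because the 4,5-olefin is deactivated by the allylic lactone oxygen, oxidation may go to the ring methylene C3 instead of the methyl, and the alcohol may be over-oxidised. The fallback sets out from 18 and comes back at 19. Photo-oxygenation of 18 (O2, tetraphenylporphyrin, visible light, CH2Cl2, 0 °C) is a Schenck ene reaction at the only electron-rich olefin; oxygen should enter at C5 from the outer face with abstraction of a C15 hydrogen and give the 5β-hydroperoxy-4(15)-ene F1. Reduction with PPh3 should give the allylic alcohol F2. A 1,3-hydroxyl transposition catalysed by Ph3SiOReO3 (Et2O, 0 °C) should then move the oxygen to C15 and re-form the trisubstituted C4=C5 olefin, which is 19 (either geometry serves step 15).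

Step 13 (radical deoxygenation at C1). The thiocarbonate may close onto the neighbouring tertiary hydroxyl, and the cyclic thionocarbonate would then fragment at C10; stannyl or carbon radicals may also add to the methylene lactone. The fallback sets out from 16 and comes back at 18. The secondary C1 alcohol of 16 is oxidised with Dess–Martin periodinane (CH2Cl2, rt) to the α-hydroxy ketone F3, which is condensed with tosylhydrazide (MeOH, cat. AcOH) to the tosylhydrazone F4. Reduction with catecholborane (CHCl3, 0 °C) followed by NaOAc·3H2O (loss of sulfinate and dinitrogen) should give the methylene compound 18 without radical intermediates.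

Step 15 (transannular oxa-Michael addition). The equilibrium may lie on the side of the open hydroxy enal, the β-alkoxy aldehyde may revert under base, and the C10 hydroxyl may be held as the C15 hemiacetal. The fallback sets out from 20 and comes back at 22. Enal 20 is made from 19 with MnO2 as before, and the ring closure is then run under amine catalysis (pyrrolidine 20 mol%, PhCO2H, CH2Cl2) in the presence of N-(phenylseleno)phthalimide. The enamine formed after C5–O closure should be captured at C4 as the α-phenylseleno aldehyde F5, which cannot revert. Oxidation (H2O2, pyridine, 0 °C) and selenoxide syn-elimination towards C3 should give enal 22 directly, so that step 16 is not needed.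

**Further compounds**
F1 | step 14 | 5β-hydroperoxy-10α-hydroxy-4(15)-ene isomer of 18 (5S) | C=C1C(=O)O[C@@H]2[C@@H](OO)C(=C)CCC[C@](C)(O)C[C@@H](OC(=O)[C@@]3(C)O[C@@H]3C)[C@@H]12
F2 | step 14 | 5β,10α-dihydroxy-4(15)-ene isomer of 18 (5S) | C=C1C(=O)O[C@@H]2[C@@H](O)C(=C)CCC[C@](C)(O)C[C@@H](OC(=O)[C@@]3(C)O[C@@H]3C)[C@@H]12
F3 | step 13 | 10α-hydroxy-1-oxo-1,10-dihydro derivative of 15 | C=C1C(=O)O[C@@H]2/C=C(\C)CCC(=O)[C@](C)(O)C[C@@H](OC(=O)[C@@]3(C)O[C@@H]3C)[C@@H]12
F4 | step 13 | tosylhydrazone of F3 | C=C1C(=O)O[C@@H]2/C=C(\C)CCC(=NNS(=O)(=O)c4ccc(C)cc4)[C@](C)(O)C[C@@H](OC(=O)[C@@]3(C)O[C@@H]3C)[C@@H]12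
F5 | step 15 | 4-phenylseleno derivative of 21 | C=C1C(=O)O[C@H]2[C@H]1[C@H](OC(=O)[C@@]1(C)O[C@@H]1C)C[C@]1(C)CCCC(C=O)([Se]c3ccccc3)[C@H]2O1
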